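**Retrosynthetic overview**

1. Target 22 ⇒ methyl ester 21 (saponification) ⇒ aromatic phloroglucinol 19 + prenyl carbonate 20. The C6 quaternary centre is made last, by palladium-catalysed dearomative prenylation. 19 ⇒ chromanone 10 + aldehyde 17 by reductive alkylation at C6.
2. The strategy rests on the 2,2-dimethylpyran-4-one ring (O1, C2, C3, C4, C4a, C8a): O1 sits on C8a, next to C8 with the hexanoate chain, and the C4 ketone sits on C4a, next to the C5 oxygen. The ring is closed on the aromatic stage by C-acylation (C4–C4a) and oxa-Michael addition (O1–C2) on dihydrocoumarin 4, where the C7 oxygen is tied in the side-chain lactone and the C5 oxygen is benzylated, so only the oxygen next to C8 can cyclise.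
3. 4 ⇐ phloroglucinol + (E)-hex-2-enal by carbene-catalysed [3+3] annulation (sets the side-chain stereocentre), then benzylation of the unhindered phenol.
4. Aldehyde 17 ⇐ 3,3-dimethylcyclobutanone: enol triflate, methoxycarbonylation, rhodium-catalysed asymmetric isopropenyl conjugate addition, DIBAL-H.
5. Ring order: lactone ring (temporary tether) → pyranone ring (key step) → lactone opened → carbocycle dearomatised; the cyclobutane ring is bought.

Key step: step 3

Assumption: the sense of induction of the chiral catalysts in steps 1, 8 and 11 cannot be predicted with certainty for these substrates; the antipode named in step 1 is taken to give the configuration drawn and would be exchanged for its mirror image if the first run shows the opposite sense. In steps 8 and 11 the enantiomer of each ligand is chosen so that the product drawn is formed, the sense being established on the first run.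

**Route**

Step 1
Reactants: 1 phloroglucinol (3 equiv); 2 (E)-hex-2-enal
Product: 3 (R)-5,7-dihydroxy-4-propylchroman-2-one
Conditions: (5aS,10bR)-2-mesityl-5a,10b-dihydro-4H,6H-indeno[2,1-b][1,2,4]triazolo[4,3-d][1,4]oxazin-2-ium chloride (10 mol %), K2CO3 (20 mol %), 3,3',5,5'-tetra-tert-butyl-4,4'-diphenoquinone (1.2 equiv), THF, rt
Reagents that add atoms: none
Why: Oxidative carbene catalysis turns 2 via its Breslow intermediate into the α,β-unsaturated acyl azolium, a ring carbon of 1 adds to its β-carbon (Michael/Friedel–Crafts addition, or O-acylation followed by a Coates–Claisen shift) and the neighbouring phenol lactonises with release of the carbene, a formal [3+3] annulation in which the indane wall of the triazolium shields one face of the acyl azolium and should set the benzylic centre as R; the three ring carbons of 1 are equivalent and its excess holds back a second annulation.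

Step 2
Reactants: 3 (R)-5,7-dihydroxy-4-propylchroman-2-one
Product: 4 (R)-7-(benzyloxy)-5-hydroxy-4-propylchroman-2-one
Conditions: BnBr (1.05 equiv), K2CO3 (1.1 equiv), acetone, 0 °C → rt
Reagents that add atoms: benzyl bromide, BrCc1ccccc1
Why: Williamson etherification under weak-base conditions should take place at the 7-hydroxyl, because the 5-hydroxyl lies next to the ring carbon that carries the C4 stereocentre with its propyl group and is shielded by it, while one equivalent of bromide and anhydrous K2CO3 in acetone limit bis-benzylation and leave the aryl lactone closed.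

Step 3
Reactants: 4 (R)-7-(benzyloxy)-5-hydroxy-4-propylchroman-2-one; 5 3-methylbut-2-enoyl chloride (1.3 equiv)
Product: 8 (R)-5-(benzyloxy)-2,2-dimethyl-10-propyl-2,3,9,10-tetrahydro-4H,8H-pyrano[2,3-f]chromene-4,8-dione, via aryl 3-methylbut-2-enoate 6 (not isolated), via ortho-hydroxyaryl enone 7 (not isolated)
Conditions: Bi(OTf)3 (20 mol %), toluene/MeNO2 5:1, 0 °C → 60 °C, N2 sweep
Reagents that add atoms: none
Why: Bi(OTf)3 activates the acid chloride as an acylium-type donor that acylates the one free phenol to aryl ester 6, and the ester then undergoes a Lewis acid Fries shift (or the arene is acylated directly) at the only free carbon ortho to that oxygen, the CH between the hydroxyl and the benzyloxy group, giving the chelated hydroxyaryl enone 7 and the C4–C4a bond. The phenol of 7 then adds to the activated β,β-dimethyl enone in a 6-endo-trig oxa-Michael closure that forms O1–C2 and the pyranone ring; no stereocentre is formed and the non-enolisable benzylic centre is untouched. The closest known reaction type is the metal triflate-catalysed esterification/Fries/oxa-Michael route from phenols and 3-methylbut-2-enoyl donors to 2,2-dimethylchroman-4-ones. Selectivity between the two free ring carbons is secured by delivery from the ortho ester and by the fact that only the ortho ketone can cyclise, which removes it from the reversible acylation of this crowded ring, whereas acylation at the carbon between the benzyloxy group and the lactone oxygen leads to no ring. Selectivity between the oxygens is fixed by the substrate, since one is benzylated and one is held in the lactone, so O1 ends on the carbon next to the side chain. The acid chloride/triflate pair favours acylation over conjugate hydroarylation of 6 (which would give a 4,4-dimethyldihydrocoumarin), and a catalytic, weakly oxophilic Lewis acid with HCl swept out is chosen so that the benzyl ether ortho to the new ketone stays in place.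

Step 4
Reactants: 8 (R)-5-(benzyloxy)-2,2-dimethyl-10-propyl-2,3,9,10-tetrahydro-4H,8H-pyrano[2,3-f]chromene-4,8-dione
Product: 9 methyl (3R)-3-[5-(benzyloxy)-7-hydroxy-2,2-dimethyl-4-oxo-3,4-dihydro-2H-chromen-8-yl]hexanoate
Conditions: NaOMe (1.5 equiv), MeOH/THF, 0 °C; AcOH quench
Reagents that add atoms: sodium methoxide, C[O-].[Na+]
Why: Base-mediated transesterification (methanolysis) of the aryl lactone should be fast because the leaving phenoxide is para to the aryl ketone; with the C5 oxygen still benzylated a retro-oxa-Michael opening of the pyranone could only re-close on the same oxygen (no Wessely–Moser-type isomerisation), and the stereocentre, β to the ester, cannot epimerise.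

Step 5
Reactants: 9 methyl (3R)-3-[5-(benzyloxy)-7-hydroxy-2,2-dimethyl-4-oxo-3,4-dihydro-2H-chromen-8-yl]hexanoate
Product: 10 methyl (3R)-3-(5,7-dihydroxy-2,2-dimethyl-4-oxo-3,4-dihydro-2H-chromen-8-yl)hexanoate
Conditions: H2 (1 atm), 10 % Pd/C, EtOAc, rt
Reagents that add atoms: none
Why: Hydrogenolysis of the benzyl aryl ether over palladium on carbon is selective at one atmosphere, the chelated aryl ketone, the methyl ester and the benzylic stereocentre being inert, and the freed 5-hydroxyl ends hydrogen-bonded to the C4 ketone.

Step 6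
Reactants: 11 3,3-dimethylcyclobutan-1-one
Product: 12 3,3-dimethylcyclobut-1-en-1-yl trifluoromethanesulfonate
Conditions: LiHMDS, THF, −78 °C; PhNTf2, −78 → 0 °C; NH4Cl quench
Reagents that add atoms: N-phenylbis(trifluoromethanesulfonimide), O=S(=O)(N(c1ccccc1)S(=O)(=O)C(F)(F)F)C(F)(F)F
Why: Kinetic deprotonation of the symmetrical ketone and O-sulfonylation of the lithium enolate (enol triflate formation) give the achiral cyclobutenyl triflate, the low temperature suppressing self-aldol reaction of the cyclobutanone.

Step 7
Reactants: 12 3,3-dimethylcyclobut-1-en-1-yl trifluoromethanesulfonate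
Product: 13 methyl 3,3-dimethylcyclobut-1-ene-1-carboxylate
Conditions: Pd(OAc)2 (5 mol %), 1,3-bis(diphenylphosphino)propane (5 mol %), CO (1 atm), MeOH, Et3N (1.5 equiv), DMF, 50 °C
Reagents that add atoms: carbon monoxide, [C-]#[O+]; methanol, CO
Why: Palladium-catalysed alkoxycarbonylation of an enol triflate (oxidative addition, CO insertion, methanolysis of the acylpalladium species) should deliver the strained but isolable cyclobutene ester.

Step 8
Reactants: 13 methyl 3,3-dimethylcyclobut-1-ene-1-carboxylate; 14 4,4,5,5-tetramethyl-2-(prop-1-en-2-yl)-1,3,2-dioxaborolane (2 equiv)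
Product: 16 methyl (1R,2R)-3,3-dimethyl-2-(prop-1-en-2-yl)cyclobutane-1-carboxylate, via cis ester 15 (not isolated)
Conditions: [RhCl(C2H4)2]2 (2.5 mol %), 2,5-diphenylbicyclo[2.2.2]octa-2,5-diene (5.5 mol %, antipode giving the (2R)-ester), KOH (20 mol %), 1,4-dioxane/H2O 10:1, 40 °C; then NaOMe (0.3 equiv), MeOH, 50 °C
Reagents that add atoms: none
Why: In this Hayashi–Miyaura asymmetric conjugate addition the isopropenylrhodium species formed by transmetalation adds syn across the strained C1=C2 bond from the face left open by the chiral diene, which should set C2 as R, protonation of the rhodium enolate gives mainly the cis ester 15, and methoxide then equilibrates C1 through the ester enolate to the trans isomer, in which the ester avoids the neighbouring isopropenyl group (C1 becomes R).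

Step 9
Reactants: 16 methyl (1R,2R)-3,3-dimethyl-2-(prop-1-en-2-yl)cyclobutane-1-carboxylate
Product: 17 (1R,2R)-3,3-dimethyl-2-(prop-1-en-2-yl)cyclobutane-1-carbaldehyde
Conditions: DIBAL-H (i-Bu2AlH, 1.1 equiv), CH2Cl2, −78 °C; MeOH, aq. Rochelle salt
Reagents that add atoms: none
Why: Partial reduction of the methyl ester with DIBAL-H at −78 °C stops at the aluminium hemiacetal, which releases the aldehyde on work-up; the trans aldehyde is the thermodynamically preferred epimer, so C1 is not at risk, and the alkene is inert.

Step 10
Reactants: 10 methyl (3R)-3-(5,7-dihydroxy-2,2-dimethyl-4-oxo-3,4-dihydro-2H-chromen-8-yl)hexanoate; 17 (1R,2R)-3,3-dimethyl-2-(prop-1-en-2-yl)cyclobutane-1-carbaldehyde (1.3 equiv)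
Product: 19 methyl (3R)-3-[6-{[(1S,2R)-3,3-dimethyl-2-(prop-1-en-2-yl)cyclobutyl]methyl}-5,7-dihydroxy-2,2-dimethyl-4-oxo-3,4-dihydro-2H-chromen-8-yl]hexanoate, via ortho-quinone methide 18 (not isolated)
Conditions: L-proline (20 mol %), Hantzsch ester (diethyl 2,6-dimethyl-1,4-dihydropyridine-3,5-dicarboxylate, 1.3 equiv), EtOH, 50 °C
Reagents that add atoms: none
Why: Reductive alkylation through an ortho-quinone methide: the proline-derived iminium of 17 is attacked by C6, the only free ring carbon and the one flanked by two hydroxyls, loss of proline gives ortho-quinone methide 18, and hydride transfer from the Hantzsch ester to its exocyclic carbon restores the aromatic ring; the medium is nearly neutral, so the cyclobutane and the isopropenyl group are not exposed to cationic rearrangement, the new CH2 is not stereogenic, and any enamine epimerisation at the aldehyde α-carbon returns to the favoured trans arrangement because C2 stays fixed.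

Step 11
Reactants: 19 methyl (3R)-3-[6-{[(1S,2R)-3,3-dimethyl-2-(prop-1-en-2-yl)cyclobutyl]methyl}-5,7-dihydroxy-2,2-dimethyl-4-oxo-3,4-dihydro-2H-chromen-8-yl]hexanoate; 20 tert-butyl (3-methylbut-2-en-1-yl) carbonate (1.2 equiv)
Product: 21 methyl (3R)-3-[(6R)-6-{[(1S,2R)-3,3-dimethyl-2-(prop-1-en-2-yl)cyclobutyl]methyl}-5-hydroxy-2,2-dimethyl-6-(3-methylbut-2-en-1-yl)-4,7-dioxo-3,4,6,7-tetrahydro-2H-chromen-8-yl]hexanoate
Conditions: Pd2(dba)3·CHCl3 (2.5 mol %), DACH-phenyl ligand N,N'-(trans-cyclohexane-1,2-diyl)bis[2-(diphenylphosphanyl)benzamide] (7.5 mol %, enantiomer giving the required C6 configuration), THF, 0 °C → rt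
Reagents that add atoms: none
Why: In this Tsuji–Trost allylic alkylation run in a dearomative sense, zerovalent palladium ionises 20 with loss of CO2, the tert-butoxide formed deprotonates the acidic 7-hydroxyl, and the phloroglucinolate attacks the unsubstituted terminus of the π-prenyl complex through C6, the carbon between the two oxygens, to give the 6,6-disubstituted cyclohexadienone (linear prenyl, since attack at the dimethyl terminus would join two quaternary carbons); the chiral pocket of the ligand distinguishes the two faces of C6 and should set it as R under catalyst control, O-prenyl ethers are re-ionised and drain to the C-alkylated product, and C8 is shielded by its branched side chain.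

Step 12
Reactants: 21 methyl (3R)-3-[(6R)-6-{[(1S,2R)-3,3-dimethyl-2-(prop-1-en-2-yl)cyclobutyl]methyl}-5-hydroxy-2,2-dimethyl-6-(3-methylbut-2-en-1-yl)-4,7-dioxo-3,4,6,7-tetrahydro-2H-chromen-8-yl]hexanoate
Product: 22 (3R)-3-[(6R)-6-{[(1S,2R)-3,3-dimethyl-2-(prop-1-en-2-yl)cyclobutyl]methyl}-5-hydroxy-2,2-dimethyl-6-(3-methylbut-2-en-1-yl)-4,7-dioxo-3,4,6,7-tetrahydro-2H-chromen-8-yl]hexanoic acid (CNP0358381.1)
Conditions: LiOH·H2O (4 equiv), THF/MeOH/H2O, 0 °C → rt; 1 M HCl to pH 3
Reagents that add atoms: lithium hydroxide monohydrate, [Li+].[OH-].O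
Why: Saponification of the methyl ester with LiOH should be clean because the core is present as the delocalised enolate of its vinylogous acid and is protected from nucleophilic attack, C6 is quaternary and the side-chain centre is β to the carboxyl, so no stereocentre can epimerise, and acidification gives the target as the hydrogen-bonded enol tautomer.

**Compound list**

1 | phloroglucinol (benzene-1,3,5-triol) | Oc1cc(O)cc(O)c1 | starting material
2 | (E)-hex-2-enal | CCC/C=C/C=O | starting material
3 | (R)-5,7-dihydroxy-4-propylchroman-2-one | CCC[C@@H]1CC(=O)Oc2cc(O)cc(O)c12 | intermediate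
4 | (R)-7-(benzyloxy)-5-hydroxy-4-propylchroman-2-one | CCC[C@@H]1CC(=O)Oc2cc(OCc3ccccc3)cc(O)c12 | intermediate
5 | 3-methylbut-2-enoyl chloride | CC(C)=CC(=O)Cl | starting material
6 | (R)-7-(benzyloxy)-2-oxo-4-propylchroman-5-yl 3-methylbut-2-enoate (aryl ester, not isolated) | CCC[C@@H]1CC(=O)Oc2cc(OCc3ccccc3)cc(OC(=O)C=C(C)C)c12 | intermediate
7 | (R)-7-(benzyloxy)-5-hydroxy-6-(3-methylbut-2-enoyl)-4-propylchroman-2-one (hydroxyaryl enone, not isolated) | CCC[C@@H]1CC(=O)Oc2cc(OCc3ccccc3)c(C(=O)C=C(C)C)c(O)c12 | intermediate
8 | (R)-5-(benzyloxy)-2,2-dimethyl-10-propyl-2,3,9,10-tetrahydro-4H,8H-pyrano[2,3-f]chromene-4,8-dione (benzyl-protected chromanone–dihydrocoumarin tricycle) | CCC[C@@H]1CC(=O)Oc2cc(OCc3ccccc3)c4C(=O)CC(C)(C)Oc4c12 | intermediate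
9 | methyl (3R)-3-[5-(benzyloxy)-7-hydroxy-2,2-dimethyl-4-oxo-3,4-dihydro-2H-chromen-8-yl]hexanoate | CCC[C@H](CC(=O)OC)c1c(O)cc(OCc2ccccc2)c2C(=O)CC(C)(C)Oc12 | intermediate
10 | methyl (3R)-3-(5,7-dihydroxy-2,2-dimethyl-4-oxo-3,4-dihydro-2H-chromen-8-yl)hexanoate | CCC[C@H](CC(=O)OC)c1c(O)cc(O)c2C(=O)CC(C)(C)Oc12 | intermediate
11 | 3,3-dimethylcyclobutan-1-one | CC1(C)CC(=O)C1 | starting material
12 | 3,3-dimethylcyclobut-1-en-1-yl trifluoromethanesulfonate | CC1(C)CC(OS(=O)(=O)C(F)(F)F)=C1 | intermediate
13 | methyl 3,3-dimethylcyclobut-1-ene-1-carboxylate | COC(=O)C1=CC(C)(C)C1 | intermediate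
14 | 4,4,5,5-tetramethyl-2-(prop-1-en-2-yl)-1,3,2-dioxaborolane | CC(=C)B1OC(C)(C)C(C)(C)O1 | starting material
15 | methyl (1S,2R)-3,3-dimethyl-2-(prop-1-en-2-yl)cyclobutane-1-carboxylate (cis ester, not isolated) | C=C(C)[C@H]1[C@@H](C(=O)OC)CC1(C)C | intermediate
16 | methyl (1R,2R)-3,3-dimethyl-2-(prop-1-en-2-yl)cyclobutane-1-carboxylate (trans ester) | C=C(C)[C@H]1[C@H](C(=O)OC)CC1(C)C | intermediate
17 | (1R,2R)-3,3-dimethyl-2-(prop-1-en-2-yl)cyclobutane-1-carbaldehyde | C=C(C)[C@H]1[C@H](C=O)CC1(C)C | intermediate
18 | methyl (3R)-3-[6-{[(1S,2R)-3,3-dimethyl-2-(prop-1-en-2-yl)cyclobutyl]methylidene}-5-hydroxy-2,2-dimethyl-4,7-dioxo-3,4,6,7-tetrahydro-2H-chromen-8-yl]hexanoate (ortho-quinone methide, exocyclic C=C geometry not defined, not isolated) | CCC[C@H](CC(=O)OC)C1=C2OC(C)(C)CC(=O)C2=C(O)C(=C[C@@H]2CC(C)(C)[C@H]2C(C)=C)C1=O | intermediate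
19 | methyl (3R)-3-[6-{[(1S,2R)-3,3-dimethyl-2-(prop-1-en-2-yl)cyclobutyl]methyl}-5,7-dihydroxy-2,2-dimethyl-4-oxo-3,4-dihydro-2H-chromen-8-yl]hexanoate | CCC[C@H](CC(=O)OC)c1c(O)c(C[C@@H]2CC(C)(C)[C@H]2C(C)=C)c(O)c2C(=O)CC(C)(C)Oc12 | intermediate
20 | tert-butyl (3-methylbut-2-en-1-yl) carbonate | CC(C)=CCOC(=O)OC(C)(C)C | starting material
21 | methyl (3R)-3-[(6R)-6-{[(1S,2R)-3,3-dimethyl-2-(prop-1-en-2-yl)cyclobutyl]methyl}-5-hydroxy-2,2-dimethyl-6-(3-methylbut-2-en-1-yl)-4,7-dioxo-3,4,6,7-tetrahydro-2H-chromen-8-yl]hexanoate | C=C(C)[C@H]1[C@H](C[C@]2(CC=C(C)C)C(=O)C([C@H](CCC)CC(=O)OC)=C3OC(C)(C)CC(=O)C3=C2O)CC1(C)C | intermediate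
22 | (3R)-3-[(6R)-6-{[(1S,2R)-3,3-dimethyl-2-(prop-1-en-2-yl)cyclobutyl]methyl}-5-hydroxy-2,2-dimethyl-6-(3-methylbut-2-en-1-yl)-4,7-dioxo-3,4,6,7-tetrahydro-2H-chromen-8-yl]hexanoic acid | C=C(C)[C@H]1[C@H](C[C@]2(CC=C(C)C)C(=O)C([C@H](CCC)CC(=O)O)=C3OC(C)(C)CC(=O)C3=C2O)CC1(C)C | target

**Step count**

Total: 12 steps. Longest linear sequence: 8 steps (steps 1–5 and 10–12, from phloroglucinol). The aldehyde branch is 4 steps (6–9) and joins at step 10.

**Steps most likely to fail**

1. Step 3 (key step). The benzyl ether, once it lies ortho to the new ketone, may be lost under Lewis acid and HCl, after which either oxygen could cyclise. Ester 6 may undergo conjugate hydroarylation in place of the Fries shift, or acylation may go to the carbon between the benzyloxy group and the lactone oxygen. The fallback sets out from 4 and comes back at 8. Phenol 4 is O-acylated with 5 (Et3N, catalytic DMAP, CH2Cl2, 0 °C) and ester 6 is isolated. Irradiation at 254 nm in degassed MeCN (quartz) should then bring about a photo-Fries rearrangement, by homolysis of the aryl O–acyl bond and recombination in the solvent cage at the free ortho carbon, to enone 7. Enone 7 closes to 8 with catalytic K2CO3 in acetone, or already in the irradiated solution. No acid is present, so the benzyl ether is not at risk. The fallback makes no compound outside the list (F0).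

2. Step 11. Facial selectivity at C6 may be poor, because the two faces differ only through the distant left and right halves of the ring, and alkylation may go through oxygen or at C8. The fallback sets out from 19 and comes back at 21. The carbon between the two phenolic oxygens is prenylated without a catalyst (3-methylbut-2-en-1-yl bromide, NaOMe, MeOH, 0 °C), the classical dearomative C-alkylation of acylphloroglucinols. This should give 21 together with its C6 epimer, methyl (3R)-3-[(6S)-6-{[(1S,2R)-3,3-dimethyl-2-(prop-1-en-2-yl)cyclobutyl]methyl}-5-hydroxy-2,2-dimethyl-6-(3-methylbut-2-en-1-yl)-4,7-dioxo-3,4,6,7-tetrahydro-2H-chromen-8-yl]hexanoate F1. The two are diastereomers and would be separated by preparative HPLC.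

3. Step 8. Carborhodation at the β-carbon next to the quaternary carbon may be slow, so that protodeboronation of 14 takes over, or the enantiofacial selectivity may be low. The fallback sets out from 13 and comes back at 16. A stoichiometric cuprate addition (isopropenylmagnesium bromide, CuBr·SMe2, THF, −40 °C) is followed by NaOMe/MeOH equilibration of any cis ester, that is 15 and its enantiomer methyl (1R,2S)-3,3-dimethyl-2-(prop-1-en-2-yl)cyclobutane-1-carboxylate F2. This gives the racemic trans ester, that is 16 together with its enantiomer methyl (1S,2S)-3,3-dimethyl-2-(prop-1-en-2-yl)cyclobutane-1-carboxylate F3. The racemate is resolved by preparative chromatography on a chiral stationary phase.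

**Further compounds**

F0 | step 3 | none | none
F1 | step 11 | methyl (3R)-3-[(6S)-6-{[(1S,2R)-3,3-dimethyl-2-(prop-1-en-2-yl)cyclobutyl]methyl}-5-hydroxy-2,2-dimethyl-6-(3-methylbut-2-en-1-yl)-4,7-dioxo-3,4,6,7-tetrahydro-2H-chromen-8-yl]hexanoate | C=C(C)[C@H]1[C@H](C[C@@]2(CC=C(C)C)C(=O)C([C@H](CCC)CC(=O)OC)=C3OC(C)(C)CC(=O)C3=C2O)CC1(C)C
F2 | step 8 | methyl (1R,2S)-3,3-dimethyl-2-(prop-1-en-2-yl)cyclobutane-1-carboxylate | C=C(C)[C@@H]1[C@H](C(=O)OC)CC1(C)C
F3 | step 8 | methyl (1S,2S)-3,3-dimethyl-2-(prop-1-en-2-yl)cyclobutane-1-carboxylate | C=C(C)[C@@H]1[C@@H](C(=O)OC)CC1(C)C
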